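**Retrosynthetic overview**

1. Numbering: carbocycle C1 (acyloxy carbon), C2 (ketone), C3 (methyl-bearing epoxide carbon), C4 (epoxide CH), C5 (CH2), C6 (side-chain carbon); side chain C7 (oxirane carbon), C8 (enone carbonyl).
2. Side chain last: the C8–alkenyl bond by alkenylchromium addition to a C7 epoxy aldehyde and oxidation; the C7 oxirane by amine-catalysed epoxidation of an α-methylene aldehyde grown from a CH2CH2O arm on C6.
3. Ring oxygens: C1–O by enolate hydroxylation trans to the C6 arm; the C3–C4 epoxide by carbinol-directed epoxidation of the cis allylic alcohol of a 2-methylcyclohex-2-enone, because peroxide addition to the enone itself would place the oxygen trans to the arm.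
4. Key disconnection: that enone is cut at C3=C4 (aldol condensation) and C1–C6 (Michael addition) into tert-butyl 3-oxopentanoate and an (E)-5-silyloxypent-2-enal; the enabling feature is that the C2 carbonyl and C4 stand 1,5 to each other through C1–C6–C5 of the six-membered ring, with methyl-bearing C3 as the enolisable carbon between them.
5. Ring order: carbocycle (step 3), then the C3–C4 oxirane (step 5), then the side-chain oxirane (step 12).

Key step: step 3

Remark on the chemistry: 6 and 7 are epimeric at C1 and 22 at its new carbinol carbon; these centres disappear in steps 3 and 15 and are left undefined in the SMILES.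

**Route**

Step 1
Reactants: 1 but-3-en-1-ol
Product: 2 tert-butyl(but-3-en-1-yloxy)diphenylsilane
Conditions: t-BuPh2SiCl, imidazole, CH2Cl2, 0 °C to rt
Reagents that add atoms: tert-butyl(chloro)diphenylsilane, CC(C)(C)[Si](Cl)(c1ccccc1)c1ccccc1
Why: Silylation of a primary alcohol; the tert-butyldiphenylsilyl ether is chosen because it should survive the acid of step 3 and still leave with fluoride in step 9.

Step 2
Reactants: 2 tert-butyl(but-3-en-1-yloxy)diphenylsilane; 3 (E)-but-2-enal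
Product: 4 (E)-5-(tert-butyldiphenylsilyloxy)pent-2-enal
Conditions: second-generation Grubbs catalyst RuCl2(=CHPh)(PCy3)(H2IMes) (3 mol%), excess 3, CH2Cl2, 40 °C
Reagents that add atoms: none
Why: Olefin cross-metathesis of a terminal alkene with crotonaldehyde should give the E-enal under thermodynamic control, with propene leaving.

Step 3
Reactants: 4 (E)-5-(tert-butyldiphenylsilyloxy)pent-2-enal; 5 tert-butyl 3-oxopentanoate
Product: 8 (5S)-5-[2-(tert-butyldiphenylsilyloxy)ethyl]-2-methylcyclohex-2-en-1-one, via Michael adduct 6 (not isolated), via cyclohexenone tert-butyl ester 7 (not isolated)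
Conditions: (S)-2-{bis[3,5-bis(trifluoromethyl)phenyl](trimethylsilyloxy)methyl}pyrrolidine (10 mol%), PhCO2H (10 mol%), toluene, rt; then TsOH·H2O (20 mol%), toluene, 80 °C
Reagents that add atoms: none
Why: The (S)-diarylprolinol silyl ether turns enal 4 into an iminium ion whose face next to the diaryl(silyloxy)methyl group is blocked, so the enol of β-ketoester 5 adds to the β-carbon from the open face and sets C6, and hydrolysis frees aldehyde 6 and the amine. TsOH then enolises the ethyl ketone toward C3, which attacks the aldehyde carbon C4 in an intramolecular aldol reaction (6-(enolendo)-exo-trig, the only closure that gives a six-membered ring), and dehydration into conjugation with the C2 carbonyl gives 7 with the C3=C4 bond in place. The tert-butyl ester, needed only to acidify C1 for the Michael step, leaves under the same acid as 2-methylpropene and CO2. The closest known reaction type is the amine-catalysed Michael addition/aldol condensation of β-ketoesters with enals to 5-substituted cyclohex-2-enones, a catalytic asymmetric Robinson-type annulation. The only stereocentre that survives is C6, controlled by the catalyst, and the enone delivered is the template from which C3, C4 and C1 are set in steps 4 to 7. The step needs 1,4- over 1,2-addition (secured by iminium activation of an unbranched β-alkyl enal), ring closure through C3 only (secured by ring size) and a silyl ether that survives hot acid (secured by the tert-butyldiphenylsilyl group).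

Step 4
Reactants: 8 (5S)-5-[2-(tert-butyldiphenylsilyloxy)ethyl]-2-methylcyclohex-2-en-1-one
Product: 9 (1R,5S)-5-[2-(tert-butyldiphenylsilyloxy)ethyl]-2-methylcyclohex-2-en-1-ol
Conditions: NaBH4, CeCl3·7H2O, MeOH, −78 to 0 °C
Reagents that add atoms: none
Why: Luche 1,2-reduction; axial hydride delivery to the half-chair with the C6 arm pseudo-equatorial should give the carbinol cis to the arm, as in the carvone to cis-carveol reduction.

Step 5
Reactants: 9 (1R,5S)-5-[2-(tert-butyldiphenylsilyloxy)ethyl]-2-methylcyclohex-2-en-1-ol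
Product: 10 (1R,2R,4S,6S)-4-[2-(tert-butyldiphenylsilyloxy)ethyl]-1-methyl-7-oxabicyclo[4.1.0]heptan-2-ol
Conditions: VO(acac)2 (5 mol%), t-BuOOH (decane), CH2Cl2, 0 °C to rt
Reagents that add atoms: tert-butyl hydroperoxide, CC(C)(C)OO
Why: Vanadium-catalysed hydroxyl-directed epoxidation delivers oxygen to the face of the allylic hydroxyl, so C3 and C4 are set with the epoxide cis to the carbinol and hence cis to the C6 arm.

Step 6
Reactants: 10 (1R,2R,4S,6S)-4-[2-(tert-butyldiphenylsilyloxy)ethyl]-1-methyl-7-oxabicyclo[4.1.0]heptan-2-ol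
Product: 11 (1S,4R,6S)-4-[2-(tert-butyldiphenylsilyloxy)ethyl]-1-methyl-7-oxabicyclo[4.1.0]heptan-2-one
Conditions: Dess–Martin periodinane, CH2Cl2, 0 °C to rt
Reagents that add atoms: none
Why: Dess–Martin oxidation returns the C2 ketone under near-neutral conditions; C3 is quaternary, so no stereocentre can epimerise.

Step 7
Reactants: 11 (1S,4R,6S)-4-[2-(tert-butyldiphenylsilyloxy)ethyl]-1-methyl-7-oxabicyclo[4.1.0]heptan-2-one
Product: 12 (1S,3S,4R,6S)-4-[2-(tert-butyldiphenylsilyloxy)ethyl]-3-hydroxy-1-methyl-7-oxabicyclo[4.1.0]heptan-2-one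
Conditions: KN(SiMe3)2, THF, −78 °C; then 3-phenyl-2-(phenylsulfonyl)oxaziridine, −78 °C; AcOH quench
Reagents that add atoms: 3-phenyl-2-(phenylsulfonyl)oxaziridine, O=S(=O)(c1ccccc1)N1OC1c1ccccc1
Why: Enolate hydroxylation with the Davis oxaziridine; the ketone can enolise only toward C1 because C3 is quaternary, and the oxidant should approach anti to the adjacent C6 arm to give the trans, diequatorial hydroxy ketone, which is also the thermodynamically preferred epimer at this enolisable centre.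

Step 8
Reactants: 12 (1S,3S,4R,6S)-4-[2-(tert-butyldiphenylsilyloxy)ethyl]-3-hydroxy-1-methyl-7-oxabicyclo[4.1.0]heptan-2-one; 13 3-methylbutanoyl chloride
Product: 14 (1S,3S,4R,6S)-4-[2-(tert-butyldiphenylsilyloxy)ethyl]-1-methyl-2-oxo-7-oxabicyclo[4.1.0]heptan-3-yl 3-methylbutanoate
Conditions: pyridine, DMAP (5 mol%), CH2Cl2, 0 °C
Reagents that add atoms: none
Why: DMAP-catalysed acylation of the secondary α-hydroxy ketone with retention at C1.

Step 9
Reactants: 14 (1S,3S,4R,6S)-4-[2-(tert-butyldiphenylsilyloxy)ethyl]-1-methyl-2-oxo-7-oxabicyclo[4.1.0]heptan-3-yl 3-methylbutanoate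
Product: 15 (1S,3S,4R,6S)-4-(2-hydroxyethyl)-1-methyl-2-oxo-7-oxabicyclo[4.1.0]heptan-3-yl 3-methylbutanoate
Conditions: HF·pyridine, pyridine, THF, 0 °C to rt
Reagents that add atoms: none
Why: Fluoride-mediated desilylation under pyridine-buffered conditions should spare the epoxy ketone and the ester.

Step 10
Reactants: 15 (1S,3S,4R,6S)-4-(2-hydroxyethyl)-1-methyl-2-oxo-7-oxabicyclo[4.1.0]heptan-3-yl 3-methylbutanoate
Product: 16 (1S,3S,4S,6S)-1-methyl-2-oxo-4-(2-oxoethyl)-7-oxabicyclo[4.1.0]heptan-3-yl 3-methylbutanoate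
Conditions: Dess–Martin periodinane, CH2Cl2, 0 °C to rt
Reagents that add atoms: none
Why: Dess–Martin oxidation of the primary alcohol to the aldehyde without over-oxidation.

Step 11
Reactants: 16 (1S,3S,4S,6S)-1-methyl-2-oxo-4-(2-oxoethyl)-7-oxabicyclo[4.1.0]heptan-3-yl 3-methylbutanoate
Product: 17 (1S,3S,4S,6S)-1-methyl-2-oxo-4-(3-oxoprop-1-en-2-yl)-7-oxabicyclo[4.1.0]heptan-3-yl 3-methylbutanoate
Conditions: CH2=NMe2+ I− (Eschenmoser's salt), Et3N, CH2Cl2, rt
Reagents that add atoms: N,N-dimethylmethyleneiminium iodide, C=[N+](C)C.[I-]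
Why: Mannich reaction at the aldehyde α-carbon (C7) followed by elimination of dimethylamine (α-methylenation) installs the C7 methylene; the aldehyde enolises far more readily than the hindered ring ketone.

Step 12
Reactants: 17 (1S,3S,4S,6S)-1-methyl-2-oxo-4-(3-oxoprop-1-en-2-yl)-7-oxabicyclo[4.1.0]heptan-3-yl 3-methylbutanoate
Product: 18 (1S,3S,4R,6S)-4-[(2R)-2-formyloxiran-2-yl]-1-methyl-2-oxo-7-oxabicyclo[4.1.0]heptan-3-yl 3-methylbutanoate
Conditions: 2-{diphenyl[(methyldiphenylsilyl)oxy]methyl}pyrrolidine (10 mol%, enantiomer as required for the (R)-oxirane), 35% aq. H2O2, hexane, rt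
Reagents that add atoms: hydrogen peroxide, OO
Why: Amine-catalysed nucleophilic epoxidation of an α-substituted acrolein: H2O2 adds to the CH2 terminus of the iminium ion and the β-hydroperoxy enamine closes onto C7 on the face away from the catalyst's shielding group, which with the chosen catalyst enantiomer should give the (R)-oxirane under reagent control.

Step 13
Reactants: 19 2-methylbut-3-yn-2-ol
Product: 21 (E)-4-iodo-2-methylbut-3-en-2-ol, via vinylstannane 20 (not isolated)
Conditions: Bu3SnH, PdCl2(PPh3)2 (2 mol%), THF, 0 °C to rt; then I2, CH2Cl2, 0 °C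
Reagents that add atoms: iodine, II; tributyltin hydride, CCCC[SnH](CCCC)CCCC (supplies the stannyl group of 20)
Why: Palladium-catalysed syn-hydrostannation places tin on the terminal carbon of the hindered propargylic alcohol, and iododestannylation proceeds with retention to give the E-vinyl iodide.

Step 14
Reactants: 18 (1S,3S,4R,6S)-4-[(2R)-2-formyloxiran-2-yl]-1-methyl-2-oxo-7-oxabicyclo[4.1.0]heptan-3-yl 3-methylbutanoate; 21 (E)-4-iodo-2-methylbut-3-en-2-ol
Product: 22 (1S,3S,4R,6S)-4-{(2R)-2-[(2E)-1,4-dihydroxy-4-methylpent-2-en-1-yl]oxiran-2-yl}-1-methyl-2-oxo-7-oxabicyclo[4.1.0]heptan-3-yl 3-methylbutanoate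
Conditions: CrCl2 (6 equiv), NiCl2 (2 mol%), DMSO, rt
Reagents that add atoms: none
Why: Nozaki–Hiyama–Kishi coupling; the alkenylchromium reagent adds to aldehydes in preference to ketones and esters, tolerates the free tertiary hydroxyl and keeps the E geometry.

Step 15
Reactants: 22 (1S,3S,4R,6S)-4-{(2R)-2-[(2E)-1,4-dihydroxy-4-methylpent-2-en-1-yl]oxiran-2-yl}-1-methyl-2-oxo-7-oxabicyclo[4.1.0]heptan-3-yl 3-methylbutanoate
Product: 23 (1S,3S,4R,6S)-4-{(2R)-2-[(2E)-4-hydroxy-4-methylpent-2-enoyl]oxiran-2-yl}-1-methyl-2-oxo-7-oxabicyclo[4.1.0]heptan-3-yl 3-methylbutanoate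
Conditions: Dess–Martin periodinane, CH2Cl2, 0 °C
Reagents that add atoms: none
Why: Dess–Martin oxidation of the secondary allylic alcohol gives the enone and removes the undefined carbinol centre; the tertiary alcohol cannot be oxidised.

**Compound list**

1 | but-3-en-1-ol | C=CCCO | starting material
2 | tert-butyl(but-3-en-1-yloxy)diphenylsilane | C=CCCO[Si](c1ccccc1)(c1ccccc1)C(C)(C)C | intermediate
3 | (E)-but-2-enal | C/C=C/C=O | starting material
4 | (E)-5-(tert-butyldiphenylsilyloxy)pent-2-enal | O=C/C=C/CCO[Si](c1ccccc1)(c1ccccc1)C(C)(C)C | intermediate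
5 | tert-butyl 3-oxopentanoate | CCC(=O)CC(=O)OC(C)(C)C | starting material
6 | tert-butyl 2-[(3R)-5-(tert-butyldiphenylsilyloxy)-1-oxopentan-3-yl]-3-oxopentanoate (epimers at C2 of the pentanoate) | CCC(=O)C(C(=O)OC(C)(C)C)[C@@H](CC=O)CCO[Si](c1ccccc1)(c1ccccc1)C(C)(C)C | intermediate
7 | tert-butyl (6S)-6-[2-(tert-butyldiphenylsilyloxy)ethyl]-3-methyl-2-oxocyclohex-3-ene-1-carboxylate (epimers at C1) | CC(C)(C)OC(=O)C1C(=O)C(C)=CC[C@H]1CCO[Si](c1ccccc1)(c1ccccc1)C(C)(C)C | intermediate
8 | (5S)-5-[2-(tert-butyldiphenylsilyloxy)ethyl]-2-methylcyclohex-2-en-1-one | C1C(=O)C(C)=CC[C@H]1CCO[Si](c1ccccc1)(c1ccccc1)C(C)(C)C | intermediate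
9 | (1R,5S)-5-[2-(tert-butyldiphenylsilyloxy)ethyl]-2-methylcyclohex-2-en-1-ol (hydroxyl cis to the arm) | C1[C@@H](O)C(C)=CC[C@H]1CCO[Si](c1ccccc1)(c1ccccc1)C(C)(C)C | intermediate
10 | (1R,2R,4S,6S)-4-[2-(tert-butyldiphenylsilyloxy)ethyl]-1-methyl-7-oxabicyclo[4.1.0]heptan-2-ol (hydroxyl, epoxide oxygen and arm on one face) | C1[C@@H](O)[C@@]2(C)O[C@H]2C[C@H]1CCO[Si](c1ccccc1)(c1ccccc1)C(C)(C)C | intermediate
11 | (1S,4R,6S)-4-[2-(tert-butyldiphenylsilyloxy)ethyl]-1-methyl-7-oxabicyclo[4.1.0]heptan-2-one | C1C(=O)[C@@]2(C)O[C@H]2C[C@H]1CCO[Si](c1ccccc1)(c1ccccc1)C(C)(C)C | intermediate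
12 | (1S,3S,4R,6S)-4-[2-(tert-butyldiphenylsilyloxy)ethyl]-3-hydroxy-1-methyl-7-oxabicyclo[4.1.0]heptan-2-one | O[C@@H]1C(=O)[C@@]2(C)O[C@H]2C[C@H]1CCO[Si](c1ccccc1)(c1ccccc1)C(C)(C)C | intermediate
13 | 3-methylbutanoyl chloride | CC(C)CC(Cl)=O | starting material
14 | (1S,3S,4R,6S)-4-[2-(tert-butyldiphenylsilyloxy)ethyl]-1-methyl-2-oxo-7-oxabicyclo[4.1.0]heptan-3-yl 3-methylbutanoate | CC(C)CC(=O)O[C@@H]1C(=O)[C@@]2(C)O[C@H]2C[C@H]1CCO[Si](c1ccccc1)(c1ccccc1)C(C)(C)C | intermediate
15 | (1S,3S,4R,6S)-4-(2-hydroxyethyl)-1-methyl-2-oxo-7-oxabicyclo[4.1.0]heptan-3-yl 3-methylbutanoate | CC(C)CC(=O)O[C@@H]1C(=O)[C@@]2(C)O[C@H]2C[C@H]1CCO | intermediate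
16 | (1S,3S,4S,6S)-1-methyl-2-oxo-4-(2-oxoethyl)-7-oxabicyclo[4.1.0]heptan-3-yl 3-methylbutanoate | CC(C)CC(=O)O[C@@H]1C(=O)[C@@]2(C)O[C@H]2C[C@H]1CC=O | intermediate
17 | (1S,3S,4S,6S)-1-methyl-2-oxo-4-(3-oxoprop-1-en-2-yl)-7-oxabicyclo[4.1.0]heptan-3-yl 3-methylbutanoate | CC(C)CC(=O)O[C@@H]1C(=O)[C@@]2(C)O[C@H]2C[C@H]1C(=C)C=O | intermediate
18 | (1S,3S,4R,6S)-4-[(2R)-2-formyloxiran-2-yl]-1-methyl-2-oxo-7-oxabicyclo[4.1.0]heptan-3-yl 3-methylbutanoate | CC(C)CC(=O)O[C@@H]1C(=O)[C@@]2(C)O[C@H]2C[C@H]1[C@]1(C=O)CO1 | intermediate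
19 | 2-methylbut-3-yn-2-ol | CC(C)(O)C#C | starting material
20 | (E)-2-methyl-4-(tributylstannyl)but-3-en-2-ol | CCCC[Sn](CCCC)(CCCC)/C=C/C(C)(C)O | intermediate
21 | (E)-4-iodo-2-methylbut-3-en-2-ol | CC(C)(O)/C=C/I | intermediate
22 | (1S,3S,4R,6S)-4-{(2R)-2-[(2E)-1,4-dihydroxy-4-methylpent-2-en-1-yl]oxiran-2-yl}-1-methyl-2-oxo-7-oxabicyclo[4.1.0]heptan-3-yl 3-methylbutanoate (carbinol epimers) | CC(C)CC(=O)O[C@@H]1C(=O)[C@@]2(C)O[C@H]2C[C@H]1[C@]1(C(O)/C=C/C(C)(C)O)CO1 | intermediate
23 | (1S,3S,4R,6S)-4-{(2R)-2-[(2E)-4-hydroxy-4-methylpent-2-enoyl]oxiran-2-yl}-1-methyl-2-oxo-7-oxabicyclo[4.1.0]heptan-3-yl 3-methylbutanoate | CC(C)CC(=O)O[C@@H]1C(=O)[C@@]2(C)O[C@H]2C[C@H]1[C@]1(C(=O)/C=C/C(C)(C)O)CO1 | target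

**Step count**

Total steps: 15. Longest linear sequence: 14 steps (steps 1 to 12, 14 and 15, from but-3-en-1-ol); step 13 is a one-step side branch.

**Steps most likely to fail**

Step 3. The acid stage may strip the silyl ether or divert the Michael adduct into a cyclic hemiacetal or pyran instead of the carbocycle, and reversible Michael addition in hot acid may erode the enantiomeric purity at C6. The fallback closes the same C3=C4 bond by olefin metathesis, sets out from 4 and comes back at 8. Conjugate addition of dimethyl malonate to 4 under the same iminium catalyst (EtOH, 0 °C) would give dimethyl 2-[(3R)-5-(tert-butyldiphenylsilyloxy)-1-oxopentan-3-yl]propanedioate F1. Wittig methylenation of the aldehyde (Ph3P=CH2, 2.2 equiv, THF, −78 to 0 °C) would give dimethyl 2-[(3S)-1-(tert-butyldiphenylsilyloxy)hex-5-en-3-yl]propanedioate F2. Krapcho demethoxycarbonylation (LiCl, wet DMSO, 150 °C) would give methyl (3S)-3-[2-(tert-butyldiphenylsilyloxy)ethyl]hex-5-enoate F3. Treatment with MeNH(OMe)·HCl and i-PrMgCl (THF, −20 °C) would give (3S)-3-[2-(tert-butyldiphenylsilyloxy)ethyl]-N-methoxy-N-methylhex-5-enamide F4, and CH2=C(CH3)MgBr (THF, 0 °C) would give (5S)-5-[2-(tert-butyldiphenylsilyloxy)ethyl]-2-methylocta-1,7-dien-3-one F5. Ring-closing metathesis with the second-generation Grubbs catalyst RuCl2(=CHPh)(PCy3)(H2IMes) (CH2Cl2, 40 °C) then joins C3 and C4 and returns 8.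

Step 12. Facial selectivity may be poor if the catalyst's preference opposes the bias of the neighbouring C6 centre, the enal may isomerise through a dienamine, and the epoxy aldehyde may decompose under the peroxide conditions. The fallback replaces amine catalysis by a tartrate-controlled epoxidation of the allylic alcohol, sets out from 17 and comes back at 18. Chemoselective 1,2-reduction of the enal with LiAlH(O-t-Bu)3 (THF, −78 °C, the hindered ring ketone should be left alone) would give (1S,3S,4S,6S)-4-(3-hydroxyprop-1-en-2-yl)-1-methyl-2-oxo-7-oxabicyclo[4.1.0]heptan-3-yl 3-methylbutanoate F6. Sharpless asymmetric epoxidation (Ti(O-i-Pr)4, L-(+)-diethyl tartrate, t-BuOOH, 4 Å molecular sieves, CH2Cl2, −20 °C) would give (1S,3S,4R,6S)-4-[(2S)-2-(hydroxymethyl)oxiran-2-yl]-1-methyl-2-oxo-7-oxabicyclo[4.1.0]heptan-3-yl 3-methylbutanoate F7, and Dess–Martin oxidation of the primary alcohol returns 18.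

Step 14. Divalent chromium may reductively open the α,β-epoxy ketone or the epoxy aldehyde, and addition to the aldehyde on a quaternary carbon may be slow. The fallback uses an alkenylzinc reagent, which involves no reducing metal, sets out from 18 and comes back at 22. Hydrozirconation of 2-methyl-2-(trimethylsilyloxy)but-3-yne with Cp2Zr(H)Cl (CH2Cl2, rt), transmetalation with Zn(CH3)2 at −65 °C and addition of 18 at 0 °C would give (1S,3S,4R,6S)-4-{(2R)-2-[(2E)-1-hydroxy-4-methyl-4-(trimethylsilyloxy)pent-2-en-1-yl]oxiran-2-yl}-1-methyl-2-oxo-7-oxabicyclo[4.1.0]heptan-3-yl 3-methylbutanoate F8. Brief treatment with aqueous citric acid in THF removes the trimethylsilyl group and returns 22.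

**Further compounds**

F1 | step 3 | dimethyl 2-[(3R)-5-(tert-butyldiphenylsilyloxy)-1-oxopentan-3-yl]propanedioate | COC(=O)C(C(=O)OC)[C@@H](CC=O)CCO[Si](c1ccccc1)(c1ccccc1)C(C)(C)C
F2 | step 3 | dimethyl 2-[(3S)-1-(tert-butyldiphenylsilyloxy)hex-5-en-3-yl]propanedioate | COC(=O)C(C(=O)OC)[C@@H](CC=C)CCO[Si](c1ccccc1)(c1ccccc1)C(C)(C)C
F3 | step 3 | methyl (3S)-3-[2-(tert-butyldiphenylsilyloxy)ethyl]hex-5-enoate | COC(=O)C[C@@H](CC=C)CCO[Si](c1ccccc1)(c1ccccc1)C(C)(C)C
F4 | step 3 | (3S)-3-[2-(tert-butyldiphenylsilyloxy)ethyl]-N-methoxy-N-methylhex-5-enamide | CON(C)C(=O)C[C@@H](CC=C)CCO[Si](c1ccccc1)(c1ccccc1)C(C)(C)C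
F5 | step 3 | (5S)-5-[2-(tert-butyldiphenylsilyloxy)ethyl]-2-methylocta-1,7-dien-3-one | CC(=C)C(=O)C[C@@H](CC=C)CCO[Si](c1ccccc1)(c1ccccc1)C(C)(C)C
F6 | step 12 | (1S,3S,4S,6S)-4-(3-hydroxyprop-1-en-2-yl)-1-methyl-2-oxo-7-oxabicyclo[4.1.0]heptan-3-yl 3-methylbutanoate | CC(C)CC(=O)O[C@@H]1C(=O)[C@@]2(C)O[C@H]2C[C@H]1C(=C)CO
F7 | step 12 | (1S,3S,4R,6S)-4-[(2S)-2-(hydroxymethyl)oxiran-2-yl]-1-methyl-2-oxo-7-oxabicyclo[4.1.0]heptan-3-yl 3-methylbutanoate | CC(C)CC(=O)O[C@@H]1C(=O)[C@@]2(C)O[C@H]2C[C@H]1[C@]1(CO)CO1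
F8 | step 14 | (1S,3S,4R,6S)-4-{(2R)-2-[(2E)-1-hydroxy-4-methyl-4-(trimethylsilyloxy)pent-2-en-1-yl]oxiran-2-yl}-1-methyl-2-oxo-7-oxabicyclo[4.1.0]heptan-3-yl 3-methylbutanoate | CC(C)CC(=O)O[C@@H]1C(=O)[C@@]2(C)O[C@H]2C[C@H]1[C@]1(C(O)/C=C/C(C)(C)O[Si](C)(C)C)CO1
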